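**Plan**
1. Cuts, in retrosynthetic order:
   - the phenols and formyl groups go back to a 2,4,6-trimethoxyphenyl ring, and the C1 ketone to a C1=C5 alkene;
   - aryl–C7' and C8'–isopropyl are cut together, and C7'=C8' goes back to a C4 aldehyde;
   - C4–C7' is cut through a [2,3] shift to a C1 allylic ether, and carbonyl carbons C1 and C10 are rejoined as the ring alkene of (+)-ledene.
2. Enabling feature: benzylic C7' sits on quaternary ring carbon C4, next to C5, which carries the cyclopropane and adjoins C1. C7' bears the arene and continues as C8'H2–CH(CH3)2. Arene and isopropyl are therefore vicinal and can both be added across a C7'=C8' alkenylboronate, after which boron is removed from C8'.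
3. Forward order: no ring is built. The five- and three-membered rings survive the ozonolytic opening of ledene's seven-membered ring. Then C7' (iodomethylstannane), C8' (dichloromethylboronate), isopropyl plus arene (key step) and the two formyl carbons are attached in that order.
4. Stereochemistry: C6 and C7 come from ledene. A CBS-set C1 carbinol is relayed to C4 by the suprafacial [2,3] shift. C7' comes from the chiral palladium catalyst. C5 is set by base equilibration trans to the C7' branch.

Key step: step 13

Atom labels: C1 (ketone carbon)–C2–C3–C4 (quaternary)–C5 is the five-membered ring. C6 (on C5) and C7 are the cyclopropane CH carbons and C11 is its CMe2 carbon. C8–C9–C10(=O)–C14 is the oxobutyl chain on C7, and C15 is the methyl on C4. C7' is the benzylic carbon and C8' its neighbour. C6 and C7 keep the ledene configuration throughout.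

Remark: "mac" is the cis-1,2-dimethylacenaphthylene-1,2-diolate ligand on boron. It replaces pinacol because β-substituted alkenyl pinacol ate complexes tend to hand the alkenyl group directly to palladium.

Assumption: the sense of induction of the ferrocenyl ligand is extrapolated from simple β-alkyl alkenylboron ate complexes. If the antipode named in step 13 proves mismatched, its commercial mirror image is used with no other change.

**Step 1**
Reactants: 1 (+)-ledene
Product: 3 seco-diketone (C1 cyclopentanone plus C10 methyl ketone; C4–C7 as in 1), via secondary ozonide 2 (not isolated)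
Conditions: O3, CH2Cl2, −78 °C; then Me2S, −78 °C → rt
Reagents that add atoms: ozone, [O-][O+]=O
Why: Ozonolysis (Criegee mechanism) attacks the only alkene, the electron-rich tetrasubstituted C1=C10 bond, and reductive work-up opens the seven-membered ring to the two ketones while C4, C5, C6 and C7 stay as in 1.

**Step 2**
Reactants: 3 seco-diketone
Product: 4 C10 ethylene ketal of 3
Conditions: Me3SiOCH2CH2OSiMe3 (1.05 equiv), Me3SiOTf (2 mol %), CH2Cl2, −78 °C; pyridine quench
Reagents that add atoms: 1,2-bis(trimethylsilyloxy)ethane, C[Si](C)(C)OCCO[Si](C)(C)C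
Why: Noyori acetalisation is kinetically controlled and sterically demanding, so it should take the unhindered acyclic C10 ketone before the α-branched cyclopentanone (whose rehybridisation adds eclipsing strain), and the cold aprotic medium suppresses the six-ring intramolecular aldol paths open to 3.

**Step 3**
Reactants: 4 C10 ethylene ketal
Product: 5 C1 trimethylsilyl enol ether (C1=C5)
Conditions: Me3SiCl, Et3N, DMF, 110 °C
Reagents that add atoms: chlorotrimethylsilane, C[Si](C)(C)Cl
Why: Silyl enol ether formation under equilibrating conditions gives the thermodynamic isomer, which for a 2-alkylcyclopentanone is the tetrasubstituted C1=C5 enol ether, here also conjugated with the cyclopropane, and the ketal is inert to the basic medium.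

**Step 4**
Reactants: 5 C1 trimethylsilyl enol ether
Product: 8 enone (3-methyl-2-cyclopropylcyclopent-2-enone core; C4=C5), via C5 phenylselenide 6 (not isolated), via selenoxide 7 (not isolated)
Conditions: PhSeCl, CH2Cl2, −78 °C; then pyridine, 30% H2O2, 0 °C → rt
Reagents that add atoms: none
Why: Electrophilic selenenylation at C5 anti to the C4 methyl and selenoxide syn elimination towards the cis C4–H give the tetrasubstituted enone, because elimination towards C6–H would create a strained alkylidenecyclopropane, and the sequence avoids any cyclopropylcarbinyl metal, radical or cation.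

**Step 5**
Reactants: 8 enone
Product: 9 (1R)-allylic alcohol
Conditions: (S)-1-methyl-3,3-diphenyltetrahydro-1H,3H-pyrrolo[1,2-c][1,3,2]oxazaborole ((S)-Me-CBS, 0.2 equiv), BH3·SMe2, THF, −30 °C; MeOH, then H2O
Reagents that add atoms: none
Why: Corey–Bakshi–Shibata reduction, in which the borane-loaded oxazaborolidine binds the carbonyl lone pair anti to the larger, fully substituted alkenyl branch (C5) and delivers hydride to one face, so the (S)-catalyst should give the (1R)-alcohol 1,2-selectively under reagent control.

**Step 6**
Reactants: 9 (1R)-allylic alcohol; 10 tributyl(iodomethyl)stannane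
Product: 11 (1R)-tributylstannylmethyl ether
Conditions: KH, THF, 0 °C → rt
Reagents that add atoms: none
Why: Williamson etherification of the potassium alkoxide with the reactive iodomethylstannane, the usual entry to Still–Wittig substrates, occurs at oxygen and leaves C1 unchanged.

**Step 7**
Reactants: 11 (1R)-tributylstannylmethyl ether
Product: 13 (4S)-primary alcohol (C4 bears CH3 plus CH2OH; alkene now C1=C5), via alkoxymethyllithium 12 (not isolated)
Conditions: n-BuLi, THF, −78 → −20 °C; H2O
Reagents that add atoms: none
Why: Tin–lithium exchange starts a Still–Wittig [2,3]-sigmatropic rearrangement whose concerted suprafacial course moves the CH2O unit from the C1 oxygen to C4 on the same ring face, so the C1 configuration is transferred to quaternary C4 and C7' is installed.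

**Step 8**
Reactants: 13 (4S)-primary alcohol
Product: 14 (4S)-aldehyde
Conditions: n-Pr4N[RuO4] (5 mol %), N-methylmorpholine N-oxide, 4 Å MS, CH2Cl2, rt
Reagents that add atoms: none
Why: Ley–Griffith oxidation of a neopentyl primary alcohol stops at the aldehyde, which has no α-hydrogen and so can neither epimerise nor move its alkene into conjugation.

**Step 9**
Reactants: 15 acenaphthoquinone
Product: 16 mac diol (cis-1,2-dimethyl-1,2-dihydroacenaphthylene-1,2-diol; meso)
Conditions: AlMe3 (3 equiv), toluene, 0 °C → rt; aqueous work-up; recrystallisation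
Reagents that add atoms: trimethylaluminium, C[Al](C)C
Why: Twofold 1,2-addition of methyl to the α-diketone, in which the bulky aluminium alkoxide formed first shields its own face so that the second methyl should enter anti to it and give mainly the cis diol.

**Step 10**
Reactants: 17 dichloromethane; 16 mac diol
Product: 20 dichloromethylboronic acid mac ester, via dichloromethyllithium 18 (not isolated), via dichloromethylboronic acid 19 (not isolated)
Conditions: n-BuLi, THF, −100 °C; B(OMe)3; 5 M HCl; then 16, MgSO4, CH2Cl2, rt
Reagents that add atoms: trimethyl borate, COB(OC)OC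
Why: Deprotonation of dichloromethane, borylation of the carbenoid and hydrolysis give the boronic acid, which condenses with the cis-diol under neutral dehydrating conditions as in the standard preparation of the pinacol reagent, while any trans-diol cannot span boron and stays behind.

**Step 11**
Reactants: 14 (4S)-aldehyde; 20 dichloromethylboronic acid mac ester
Product: 21 (4R,E)-alkenylboronic acid mac ester (C4–C7'H=C8'H–B)
Conditions: CrCl2 (8 equiv), LiI (4 equiv), THF, rt
Reagents that add atoms: none
Why: Takai-type boryl olefination, in which divalent chromium reduces the dihalomethylboronate to a geminal dichromium nucleophile that adds to the non-enolisable aldehyde and eliminates to the (E)-alkenylboronate, the geometry being enforced by the bulky C4 group, with ketal, alkene and cyclopropane inert.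

**Step 12**
Reactants: 22 2,4,6-trimethoxyphenol
Product: 23 2,4,6-trimethoxyphenyl triflate
Conditions: Tf2O, pyridine, CH2Cl2, 0 °C
Reagents that add atoms: triflic anhydride, O=S(=O)(OS(=O)(=O)C(F)(F)F)C(F)(F)F
Why: O-sulfonylation of a phenol with triflic anhydride and pyridine is general and tolerates the flanking methoxy groups.

**Step 13**
Reactants: 21 (4R,E)-alkenylboronic acid mac ester; 24 isopropyllithium; 23 2,4,6-trimethoxyphenyl triflate
Product: 26 (7'R,8'S)-adduct (aryl on C7'; isopropyl plus B(mac) on C8'), via lithium isopropyl ate complex 25 (not isolated)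
Conditions: 24 (1.0 equiv), Et2O, −78 °C → rt, evaporate; 23 (1.2 equiv), Pd(OAc)2 (5 mol %), (SP,S'P)-1,1'-bis[bis(4-methoxy-3,5-dimethylphenyl)phosphino]-2,2'-bis[(R)-(dimethylamino)(phenyl)methyl]ferrocene (MandyPhos type, 6 mol %), THF, 60 °C
Reagents that add atoms: none
Why: Proposed new method: 24 adds to the boron of 21 to give ate complex 25; oxidative addition of 23 to the zerovalent palladium–bisphosphine complex gives a cationic arylpalladium species (divalent palladium) that binds the C7'=C8' alkene of 25, isopropyl migrates from boron to C8' anti to the metal while palladium bonds to C7', and reductive elimination with retention forms the aryl–C7' bond. The closest known reaction type is the palladium-catalysed enantioselective conjunctive cross-coupling of β-alkyl alkenylboron ate complexes with aryl triflates, which has not been shown for a β-tert-alkyl alkene or for a 2,6-disubstituted aryl triflate. No ring is closed. C7' (R) is set by the alkene face that the chiral ligand allows palladium to bind, hence by the catalyst and not by neighbouring quaternary C4, and C8' (S) follows from the stereospecific anti addition to the (E)-alkene and is erased in step 14. The step needs chemoselectivity for the 1,2-metalate shift over direct alkenyl transfer from boron to palladium, and the crowded mac diol is chosen because it blocks the oxygen lone pairs through which that transfer runs; the regiochemistry is inherent, since only boron-bearing C8' can receive the migrating group. Quaternary C4 offers no β-hydrogen, so only the single C8'–H could be lost from the C7'–palladium intermediate, and the wide bite angle of the ferrocenyl ligand should make reductive elimination faster than that loss.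

**Step 14**
Reactants: 26 (7'R,8'S)-adduct
Product: 28 (7'R)-isobutyl compound (C8' now CH2), via lithium phenyl ate complex 27 (not isolated)
Conditions: PhLi (1.1 equiv), THF, −78 °C → rt; then Mn(OAc)3·2H2O, 4-tert-butylcatechol, rt → 40 °C
Reagents that add atoms: none
Why: Oxidative radical protodeboronation of a secondary alkylboronic ester, in which PhLi makes boron tetracoordinate, Mn(OAc)3 removes one electron to release the C8' radical and the catechol quenches it by hydrogen-atom transfer; a catechol is preferred to a thiol because its aryloxyl radical does not add to the C1=C5 vinylcyclopropane, and C7' is untouched.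

**Step 15**
Reactants: 28 (7'R)-isobutyl compound
Product: 30 (1S,5S)-alcohol (C1–OH; cyclopropane on C5 still cis to the C7' branch), via C1 alkylborane 29 (not isolated)
Conditions: BH3·THF, THF, 0 °C → rt; then NaOH, 30% H2O2, 0 °C → rt
Reagents that add atoms: hydrogen peroxide, OO
Why: Hydroboration–oxidation puts boron on the less substituted C1 and hydrogen on C5 by syn addition from the face of the small C4 methyl, so no cyclopropylcarbinylborane arises, and material from attack on the other face converges on the same ketone 32 after steps 16 and 17.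

**Step 16**
Reactants: 30 (1S,5S)-alcohol
Product: 31 (5S)-ketone (C5 epimer of 32)
Conditions: n-Pr4N[RuO4] (5 mol %), N-methylmorpholine N-oxide, 4 Å MS, CH2Cl2, rt
Reagents that add atoms: none
Why: Ley–Griffith oxidation converts the hindered secondary alcohol into the C1 ketone under neutral conditions that spare the ketal, the cyclopropane and the electron-rich arene.

**Step 17**
Reactants: 31 (5S)-ketone
Product: 32 (5R)-ketone
Conditions: NaOMe (0.2 equiv), MeOH, 40 °C
Reagents that add atoms: none
Why: Epimerisation through the C1–C5 enolate is under thermodynamic control and should place the cyclopropyl group trans to the very large CH(aryl)(isobutyl) branch and cis to the C4 methyl, which is the target configuration, while the ketal keeps the side-chain ketone out of aldol reactions.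

**Step 18**
Reactants: 32 (5R)-ketone
Product: 33 trimethoxyaryl diketone
Conditions: p-TsOH·H2O (10 mol %), THF/H2O, rt
Reagents that add atoms: water, O
Why: Acid-catalysed acetal hydrolysis under mild aqueous conditions frees the C10 ketone without touching the aryl ethers or the cyclopropane, and C5 is already at its equilibrium configuration.

**Step 19**
Reactants: 33 trimethoxyaryl diketone
Product: 34 trimethoxy dialdehyde
Conditions: Cl2CHOMe (6 equiv), TiCl4 (8 equiv), CH2Cl2, −78 → 0 °C; then 1 M HCl
Reagents that add atoms: dichloromethyl methyl ether, COC(Cl)Cl; water, O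
Why: Rieche formylation, a twofold electrophilic aromatic substitution at the only two free ring positions, each activated by two ortho and one para methoxy group, which allows low temperature and excess reagent to carry the second formylation.

**Step 20**
Reactants: 34 trimethoxy dialdehyde
Product: 35 target CNP0217082.3
Conditions: BCl3 (8 equiv), CH2Cl2, −78 → 0 °C; then H2O
Reagents that add atoms: none
Why: Chelation-assisted aryl methyl ether cleavage, in which BCl3 bridges a formyl oxygen and the adjacent methoxy oxygen and chloride removes the methyl group; all three methoxy groups lie ortho to a formyl group, so all are cleaved at low temperature and no stereocentre is affected.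

**Compound list**
1 | (+)-ledene, (1aR,7R,7aS,7bR)-1,1,4,7-tetramethyl-1a,2,3,5,6,7,7a,7b-octahydro-1H-cyclopropa[e]azulene | CC1=C2CC[C@@H](C)[C@H]2[C@H]3[C@@H](CC1)C3(C)C | starting material
2 | secondary ozonide of 1 (1,2,4-trioxolane bridging C1 and C10) | CC12CC[C@@H]3[C@H]([C@@H]4[C@H](C)CCC4(OO1)O2)C3(C)C | intermediate
3 | seco-diketone: 3-methyl-2-[2,2-dimethyl-3-(3-oxobutyl)cyclopropyl]cyclopentanone, C4–C7 as in 1 | CC(=O)CC[C@@H]1[C@H]([C@H]2C(=O)CC[C@H]2C)C1(C)C | intermediate
4 | C10 ethylene ketal of 3 | CC1(CC[C@@H]2[C@H]([C@H]3C(=O)CC[C@H]3C)C2(C)C)OCCO1 | intermediate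
5 | C1 trimethylsilyl enol ether (C1=C5) of 4 | CC1(CC[C@@H]2[C@H](C3=C(O[Si](C)(C)C)CC[C@H]3C)C2(C)C)OCCO1 | intermediate
6 | C5 phenylselenide, PhSe trans to the C4 methyl | CC1(CC[C@@H]2[C@H]([C@@]3([Se]c4ccccc4)C(=O)CC[C@H]3C)C2(C)C)OCCO1 | intermediate
7 | selenoxide of 6 | CC1(CC[C@@H]2[C@H]([C@@]3([Se](=O)c4ccccc4)C(=O)CC[C@H]3C)C2(C)C)OCCO1 | intermediate
8 | enone: 3-methyl-2-cyclopropylcyclopent-2-enone core (C4=C5), ketal side chain | CC1(CC[C@@H]2[C@H](C3=C(C)CCC3=O)C2(C)C)OCCO1 | intermediate
9 | (1R)-allylic alcohol | CC1(CC[C@@H]2[C@H](C3=C(C)CC[C@H]3O)C2(C)C)OCCO1 | intermediate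
10 | tributyl(iodomethyl)stannane | CCCC[Sn](CCCC)(CCCC)CI | starting material
11 | (1R)-tributylstannylmethyl ether of 9 | CC1(CC[C@@H]2[C@H](C3=C(C)CC[C@H]3OC[Sn](CCCC)(CCCC)CCCC)C2(C)C)OCCO1 | intermediate
12 | (1R)-lithiomethyl ether (alkoxymethyllithium) | CC1(CC[C@@H]2[C@H](C3=C(C)CC[C@H]3OC[Li])C2(C)C)OCCO1 | intermediate
13 | (4S)-primary alcohol, C4 bearing CH3 and CH2OH, alkene C1=C5 | CC1(CC[C@@H]2[C@H](C3=CCC[C@]3(C)CO)C2(C)C)OCCO1 | intermediate
14 | (4S)-aldehyde | CC1(CC[C@@H]2[C@H](C3=CCC[C@]3(C)C=O)C2(C)C)OCCO1 | intermediate
15 | acenaphthoquinone | O=C1C(=O)c2cccc3cccc1c23 | starting material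
16 | mac diol, cis-1,2-dimethyl-1,2-dihydroacenaphthylene-1,2-diol (meso) | C[C@]1(O)c2cccc3cccc(c23)[C@@]1(C)O | intermediate
17 | dichloromethane | ClCCl | starting material
18 | dichloromethyllithium | [Li]C(Cl)Cl | intermediate
19 | dichloromethylboronic acid | OB(O)C(Cl)Cl | intermediate
20 | dichloromethylboronic acid mac ester | ClC(Cl)B1O[C@@]2(C)c3cccc4cccc(c34)[C@@]2(C)O1 | intermediate
21 | (4R,E)-alkenylboronic acid mac ester on C4 | CC1(CC[C@@H]2[C@H](C3=CCC[C@]3(C)/C=C/B3O[C@@]4(C)c5cccc6cccc(c56)[C@@]4(C)O3)C2(C)C)OCCO1 | intermediate
22 | 2,4,6-trimethoxyphenol | COc1cc(OC)c(O)c(OC)c1 | starting material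
23 | 2,4,6-trimethoxyphenyl triflate | COc1cc(OC)c(OS(=O)(=O)C(F)(F)F)c(OC)c1 | intermediate
24 | isopropyllithium | [Li]C(C)C | starting material
25 | lithium isopropyl(alkenyl) mac ate complex | CC1(CC[C@@H]2[C@H](C3=CCC[C@]3(C)/C=C/[B-]3(C(C)C)O[C@@]4(C)c5cccc6cccc(c56)[C@@]4(C)O3)C2(C)C)OCCO1.[Li+] | intermediate
26 | (4R,7'R,8'S)-adduct: aryl on C7', isopropyl and B(mac) on C8' | CC1(CC[C@@H]2[C@H](C3=CCC[C@]3(C)[C@@H]([C@@H](B3O[C@@]4(C)c5cccc6cccc(c56)[C@@]4(C)O3)C(C)C)c3c(OC)cc(OC)cc3OC)C2(C)C)OCCO1 | intermediate
27 | lithium phenyl ate complex of 26 | CC1(CC[C@@H]2[C@H](C3=CCC[C@]3(C)[C@@H]([C@@H]([B-]3(c7ccccc7)O[C@@]4(C)c5cccc6cccc(c56)[C@@]4(C)O3)C(C)C)c3c(OC)cc(OC)cc3OC)C2(C)C)OCCO1.[Li+] | intermediate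
28 | (4R,7'R)-isobutyl compound, alkene C1=C5, ketal | CC1(CC[C@@H]2[C@H](C3=CCC[C@]3(C)[C@@H](CC(C)C)c3c(OC)cc(OC)cc3OC)C2(C)C)OCCO1 | intermediate
29 | C1 alkylborane (BH2 and C5–H on the C4-methyl face) | CC1(CC[C@@H]2[C@H]([C@@H]3[C@@H](B)CC[C@]3(C)[C@@H](CC(C)C)c3c(OC)cc(OC)cc3OC)C2(C)C)OCCO1 | intermediate
30 | (1S,5S)-alcohol | CC1(CC[C@@H]2[C@H]([C@@H]3[C@@H](O)CC[C@]3(C)[C@@H](CC(C)C)c3c(OC)cc(OC)cc3OC)C2(C)C)OCCO1 | intermediate
31 | (5S)-ketone, cyclopropane cis to the C7' branch | CC1(CC[C@@H]2[C@H]([C@@H]3C(=O)CC[C@]3(C)[C@@H](CC(C)C)c3c(OC)cc(OC)cc3OC)C2(C)C)OCCO1 | intermediate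
32 | (5R)-ketone, cyclopropane trans to the C7' branch | CC1(CC[C@@H]2[C@H]([C@H]3C(=O)CC[C@]3(C)[C@@H](CC(C)C)c3c(OC)cc(OC)cc3OC)C2(C)C)OCCO1 | intermediate
33 | trimethoxyaryl diketone | CC(=O)CC[C@@H]1[C@H]([C@H]2C(=O)CC[C@]2(C)[C@@H](CC(C)C)c2c(OC)cc(OC)cc2OC)C1(C)C | intermediate
34 | trimethoxy dialdehyde | CC(=O)CC[C@@H]1[C@H]([C@H]2C(=O)CC[C@]2(C)[C@@H](CC(C)C)c2c(OC)c(C=O)c(OC)c(C=O)c2OC)C1(C)C | intermediate
35 | CNP0217082.3 (C4 R, C5 R, C6 R, C7 R, C7' R) | CC(=O)CC[C@@H]1[C@H]([C@H]2C(=O)CC[C@]2(C)[C@@H](CC(C)C)c2c(O)c(C=O)c(O)c(C=O)c2O)C1(C)C | target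

**Count**
Total step count: 20.
Longest linear sequence: 17 steps from (+)-ledene (steps 1–8, 11, 13–20).

**Steps most likely to fail**

Step 13 (new method). Several processes could defeat it:
- The crowded, electron-rich triflate may add to palladium too slowly.
- The alkenyl group may pass directly from boron to palladium without migration.
- The C7'–palladium intermediate may lose the C8' hydrogen before the hindered reductive elimination.
- Facial selection next to quaternary C4 may be poor.

The fallback uses known chemistry, sets out from aldehyde 14 and returns at 28.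
- 1,3,5-Trimethoxybenzene is lithiated with n-BuLi to 2,4,6-trimethoxyphenyllithium F1.
- F1 adds to 14 to give benzylic alcohol F2. Either C7' epimer serves, because the centre is erased in the next operation.
- Catalytic InCl3 in CH2Cl2 at low temperature ionises F2 to the strongly stabilised trimethoxybenzyl cation. Methallyltrimethylsilane captures it (Hosomi–Sakurai-type benzylic allylation) to give methallyl adduct F3.
- C7' is then set by the substrate alone, and the epimers are separated by chromatography.
- RhCl(PPh3)3 under H2 saturates only the 1,1-disubstituted alkene and delivers 28.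

Step 14. Ate formation at the very crowded boron may be incomplete. The C8' radical may also be diverted by a 1,2-aryl shift or by internal hydrogen abstraction before it is quenched.

The fallback sets out from 26 and returns at 28.
- NaOH/H2O2 oxidises the C–B bond with retention to C8' alcohol F4.
- NaH, CS2 and MeI convert F4 into S-methyl xanthate F5.
- Barton–McCombie deoxygenation (Bu3SnH, AIBN, toluene, 80 °C) gives 28.

Step 19. The strong Lewis acid and the hydrogen chloride it releases may open the gem-dimethylcyclopropane. They may also promote aldol reactions between the two ketones. The reaction may stall after the first formylation, once the ring is deactivated by a titanium-bound aldehyde.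

The fallback sets out from 33 and returns at 34.
- NBS (2 equiv, MeCN, 0 °C) gives dibromide F6.
- Twofold Suzuki–Miyaura vinylation (potassium vinyltrifluoroborate, Pd(OAc)2, SPhos, K2CO3, THF/H2O) gives divinylarene F7.
- Lemieux–Johnson cleavage (OsO4 cat., NaIO4, 2,6-lutidine, dioxane/H2O) gives 34 with no Lewis acid involved.

**Further compounds**
F1 | step 13 | 2,4,6-trimethoxyphenyllithium | COc1cc(OC)c([Li])c(OC)c1
F2 | step 13 | benzylic alcohol (C7'–OH, both epimers) | CC1(CC[C@@H]2[C@H](C3=CCC[C@]3(C)C(O)c3c(OC)cc(OC)cc3OC)C2(C)C)OCCO1
F3 | step 13 | (7'R)-methallyl adduct | CC1(CC[C@@H]2[C@H](C3=CCC[C@]3(C)[C@@H](CC(C)=C)c3c(OC)cc(OC)cc3OC)C2(C)C)OCCO1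
F4 | step 14 | C8' alcohol | CC1(CC[C@@H]2[C@H](C3=CCC[C@]3(C)[C@@H]([C@@H](O)C(C)C)c3c(OC)cc(OC)cc3OC)C2(C)C)OCCO1
F5 | step 14 | C8' S-methyl xanthate | CC1(CC[C@@H]2[C@H](C3=CCC[C@]3(C)[C@@H]([C@@H](OC(=S)SC)C(C)C)c3c(OC)cc(OC)cc3OC)C2(C)C)OCCO1
F6 | step 19 | dibromide | CC(=O)CC[C@@H]1[C@H]([C@H]2C(=O)CC[C@]2(C)[C@@H](CC(C)C)c2c(OC)c(Br)c(OC)c(Br)c2OC)C1(C)C
F7 | step 19 | divinylarene | CC(=O)CC[C@@H]1[C@H]([C@H]2C(=O)CC[C@]2(C)[C@@H](CC(C)C)c2c(OC)c(C=C)c(OC)c(C=C)c2OC)C1(C)C
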